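The 3(2H)-furanone ring is cut across C2–C1 and O–C10 (germacrane numbering: C1 ring ketone, C10 methyl-bearing carbon). This gives a methyl ketone (O, C3, C2) on the C4=C5–C6 arm and a two-carbon acyl unit (C1, C10). In one flask a Claisen C-acylation joins C2 to C1, and the diketone enol oxygen then adds 5-exo to C10 of an unmasked enal. This creates the furanone ring, the C10 quaternary centre and the C8 aldehyde. The step exploits the 1,4 relation between ring ketone C1 and oxygenated C8 across C10. Its precursors are a Z dienone and a 4,4-dimethoxytiglic active ester. The C8 aldehyde then closes the ten-membered ring by allylation with a bromomethylbutenolide.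

Key step: step 8

Remark on numbering: C1 furanone C=O, C2 furanone CH, C3 furanone O-bearing sp2 carbon, C4=C5 exocyclic alkene (C15 = CH2OAc on C4), C6 lactone O–CH, C7 ring-fusion CH, C8 methacrylate-bearing CH, C9 CH2, C10 quaternary carbon (C14 its methyl), C11–C13 the α-methylene lactone. The target is 4Z,6R,7R,8S,10R.

Remark on descriptors: the C6 descriptor is S in compounds 3–20 and R in 21–23 only because CIP priorities change when the vinyl group becomes the butenolide carbon; the spatial arrangement is the same.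

Assumption: the ProPhenol antipode written in step 1 is taken to give the 3S alcohol; if the first run shows the opposite sense, the other ligand antipode is used.

Step 1
Reactants: 1 tert-butyldimethyl(prop-2-yn-1-yloxy)silane; 2 acrolein
Product: 3 (3S)-6-[(tert-butyldimethylsilyl)oxy]hex-1-en-4-yn-3-ol
Conditions: Me2Zn, (R,R)-ProPhenol (10 mol %), Ph3PO (20 mol %), toluene, 0 °C
Reagents that add atoms: none
Why: Catalytic enantioselective alkynylation, in which the zinc alkynylide of 1 adds 1,2 to the aldehyde of 2 inside the chiral dinuclear zinc–ProPhenol complex, which selects one carbonyl face and sets C6.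

Step 2
Reactants: 3 (3S)-6-[(tert-butyldimethylsilyl)oxy]hex-1-en-4-yn-3-ol
Product: 4 (3S,4Z)-6-[(tert-butyldimethylsilyl)oxy]-5-iodohexa-1,4-dien-3-ol
Conditions: NaAlH2(OCH2CH2OCH3)2 (Red-Al), THF, 0 °C; then I2, −78 °C
Reagents that add atoms: iodine, II
Why: Alkoxide-directed trans-hydroalumination of the propargylic alcohol puts aluminium on the alkyne carbon remote from the carbinol and anti to the new C–H bond, and iodinolysis with retention should give the Z vinyl iodide with iodine cis to C6, which fixes the C4=C5 geometry.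

Step 3
Reactants: 4 (3S,4Z)-6-[(tert-butyldimethylsilyl)oxy]-5-iodohexa-1,4-dien-3-ol
Product: 5 (3S,4Z)-3,6-bis[(tert-butyldimethylsilyl)oxy]-5-iodohexa-1,4-diene
Conditions: TBSCl, imidazole, DMF, rt
Reagents that add atoms: tert-butyldimethylsilyl chloride, CC(C)(C)[Si](C)(C)Cl
Why: Routine silylation of the secondary alcohol, needed so that the Z γ-oxy enone made next cannot cyclise and dehydrate to a furan.

Step 4
Reactants: 5 (3S,4Z)-3,6-bis[(tert-butyldimethylsilyl)oxy]-5-iodohexa-1,4-diene; 6 tributyl(1-ethoxyvinyl)stannane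
Product: 8 (3Z,5S)-5-[(tert-butyldimethylsilyl)oxy]-3-{[(tert-butyldimethylsilyl)oxy]methyl}hepta-3,6-dien-2-one, via ethoxydiene 7 (not isolated)
Conditions: Pd(PPh3)4 (5 mol %), CuI (10 mol %), DMF, 60 °C; then 1 M aq. HCl, THF, 0 °C
Reagents that add atoms: water, O
Why: Stille coupling proceeds with retention of the vinyl iodide geometry, and mild hydrolysis of the resulting enol ether unveils the methyl ketone, so the acetyl group ends cis to C6 without any carbanion that could trigger silyl migration.

Step 5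
Reactants: 9 2,2-dimethoxyacetaldehyde (aqueous solution); 10 triethyl 2-phosphonopropionate
Product: 11 ethyl (2E)-4,4-dimethoxy-2-methylbut-2-enoate
Conditions: K2CO3, H2O/THF, rt
Reagents that add atoms: none
Why: Horner–Wadsworth–Emmons olefination under aqueous carbonate conditions, where the α-methyl phosphonate should give the E trisubstituted enoate.

Step 6
Reactants: 11 ethyl (2E)-4,4-dimethoxy-2-methylbut-2-enoate
Product: 12 (2E)-4,4-dimethoxy-2-methylbut-2-enoic acid
Conditions: LiOH, THF/H2O, rt; citric acid to pH 4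
Reagents that add atoms: lithium hydroxide, [Li+].[OH-]
Why: Saponification of the ethyl ester, with a work-up at pH 4 that keeps the dimethyl acetal.

Step 7
Reactants: 12 (2E)-4,4-dimethoxy-2-methylbut-2-enoic acid
Product: 13 pentafluorophenyl (2E)-4,4-dimethoxy-2-methylbut-2-enoate
Conditions: C6F5OH, DCC, CH2Cl2, 0 °C to rt
Reagents that add atoms: pentafluorophenol, Oc1c(F)c(F)c(F)c(F)c1F
Why: Carbodiimide coupling gives an active ester reactive enough to C-acylate a lithium enolate at low temperature, and its leaving group is a non-nucleophilic phenol that does not interfere with the amine catalysis of step 8.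

Step 8
Reactants: 8 (3Z,5S)-5-[(tert-butyldimethylsilyl)oxy]-3-{[(tert-butyldimethylsilyl)oxy]methyl}hepta-3,6-dien-2-one; 13 pentafluorophenyl (2E)-4,4-dimethoxy-2-methylbut-2-enoate
Product: 16 2-[(2R)-5-{(2Z,4S)-1,4-bis[(tert-butyldimethylsilyl)oxy]hexa-2,5-dien-2-yl}-2-methyl-3-oxo-2,3-dihydrofuran-2-yl]acetaldehyde, via diketone acetal 14 (not isolated), via enal diketone 15 (not isolated)
Conditions: LiN(SiMe3)2 (2.2 equiv), THF, −78 °C; 13, −78 to −30 °C; AcOH; then (R)-α,α-diphenylprolinol trimethylsilyl ether (20 mol %), 4-nitrobenzoic acid (20 mol %), H2O (5 equiv), toluene, 0 °C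
Reagents that add atoms: water, O
Why: Proposed new method: kinetic deprotonation of the methyl group of 8 and crossed Claisen C-acylation by 13 form C2–C1 and give diketone acetal 14 (the second equivalent of base takes up the diketone proton); after the acetic acid quench the chiral secondary amine turns the allylic acetal into an E iminium ion (15 is the free enal), the C3 enol oxygen adds to the β-carbon C10 to form O–C10, and enamine hydrolysis releases the aldehyde. The closest known reaction types are the acylation of ketone enolates by active esters, the 5-exo oxa-Michael closure of 1,3-diketone enols onto ene-1,4-dicarbonyl units that gives 3(2H)-furanones, and the amine-catalysed intramolecular oxa-Michael addition of phenols to β,β-disubstituted enals that gives 2,2-disubstituted chromans; new is their union in one flask with an enol oxygen as the nucleophile. The furanone ring closes 5-exo-trig. The C10 quaternary centre is set by the catalyst: the diphenyl(silyloxy)methyl group of the R amine shields one face of the E iminium ion, so the oxygen should be delivered to the other face, giving 10R independently of the remote C6 centre. The step needs α′ over γ deprotonation (kinetic base at −78 °C), C- over O-acylation and 1,2- over 1,4-attack (lithium enolate, active ester, hindered trisubstituted enoate), 5-exo attack at C10 over 6-endo attack at C9 (iminium activation makes C10 the electrophilic site), and an iminium pathway faster than the uncatalysed closure (neutral diketone, low temperature).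

Step 9
Reactants: 16 2-[(2R)-5-{(2Z,4S)-1,4-bis[(tert-butyldimethylsilyl)oxy]hexa-2,5-dien-2-yl}-2-methyl-3-oxo-2,3-dihydrofuran-2-yl]acetaldehyde
Product: 17 2-[(2R)-5-[(2Z,4S)-1,4-dihydroxyhexa-2,5-dien-2-yl]-2-methyl-3-oxo-2,3-dihydrofuran-2-yl]acetaldehyde
Conditions: HF·pyridine, pyridine, THF, 0 °C to rt
Reagents that add atoms: none
Why: Fluoride-driven cleavage of both silyl ethers under pyridine-buffered conditions that should leave the aldehyde, the vinylogous ester and C10 untouched; the diol is used at once because the free C6 hydroxyl lies cis to the furanone C3.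

Step 10
Reactants: 17 2-[(2R)-5-[(2Z,4S)-1,4-dihydroxyhexa-2,5-dien-2-yl]-2-methyl-3-oxo-2,3-dihydrofuran-2-yl]acetaldehyde
Product: 18 (2Z,4S)-4-hydroxy-2-[(5R)-5-methyl-4-oxo-5-(2-oxoethyl)-4,5-dihydrofuran-2-yl]hexa-2,5-dien-1-yl acetate
Conditions: AcCl, 2,4,6-collidine, CH2Cl2, −78 °C
Reagents that add atoms: acetyl chloride, CC(Cl)=O
Why: Kinetically selective acetylation of the primary allylic alcohol (C15) over the hindered secondary doubly allylic alcohol (C6) with a hindered pyridine base at low temperature.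

Step 11
Reactants: 18 (2Z,4S)-4-hydroxy-2-[(5R)-5-methyl-4-oxo-5-(2-oxoethyl)-4,5-dihydrofuran-2-yl]hexa-2,5-dien-1-yl acetate; 19 2-(bromomethyl)acrylic acid
Product: 20 (3S,4Z)-6-acetoxy-5-[(5R)-5-methyl-4-oxo-5-(2-oxoethyl)-4,5-dihydrofuran-2-yl]hexa-1,4-dien-3-yl 2-(bromomethyl)acrylate
Conditions: DCC, DMAP (10 mol %), CH2Cl2, 0 °C
Reagents that add atoms: none
Why: Steglich esterification of the C6 alcohol, with low temperature and only catalytic DMAP to limit amine attack on the allylic bromide.

Step 12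
Reactants: 20 (3S,4Z)-6-acetoxy-5-[(5R)-5-methyl-4-oxo-5-(2-oxoethyl)-4,5-dihydrofuran-2-yl]hexa-1,4-dien-3-yl 2-(bromomethyl)acrylate
Product: 21 (2Z)-3-[(2R)-4-(bromomethyl)-5-oxo-2,5-dihydrofuran-2-yl]-2-[(5R)-5-methyl-4-oxo-5-(2-oxoethyl)-4,5-dihydrofuran-2-yl]prop-2-en-1-yl acetate
Conditions: second-generation Hoveyda–Grubbs catalyst (10 mol %), toluene, 80 °C
Reagents that add atoms: none
Why: Ring-closing metathesis between the terminal vinyl group and the 1,1-disubstituted acrylate should give the butenolide with loss of ethylene, the other alkenes being trisubstituted and conjugated and therefore inert.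

Step 13
Reactants: 21 (2Z)-3-[(2R)-4-(bromomethyl)-5-oxo-2,5-dihydrofuran-2-yl]-2-[(5R)-5-methyl-4-oxo-5-(2-oxoethyl)-4,5-dihydrofuran-2-yl]prop-2-en-1-yl acetate
Product: 22 (4Z,6R,7R,8S,10R)-15-acetoxy-8-hydroxy-1-oxo-3,10-epoxygermacra-2,4,11(13)-trien-12,6-olide
Conditions: CrCl2 (excess), THF, rt, slow addition at high dilution
Reagents that add atoms: none
Why: Nozaki–Hiyama-type intramolecular allylation, in which the allylchromium species adds through its γ-carbon C7 to the aldehyde in a chair six-membered transition state, anti to the C6 substituent of the butenolide (trans lactone, 7R) and with the ring carbon trans to the metal-bearing CH2 equatorial (anti C7/C8 relation, 8S), while the allylic shift creates the exocyclic methylene and the C7–C8 bond closes the ten-membered ring.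

Step 14
Reactants: 22 (4Z,6R,7R,8S,10R)-15-acetoxy-8-hydroxy-1-oxo-3,10-epoxygermacra-2,4,11(13)-trien-12,6-olide
Product: 23 (4Z,6R,7R,8S,10R)-15-acetoxy-8-(methacryloyloxy)-1-oxo-3,10-epoxygermacra-2,4,11(13)-trien-12,6-olide
Conditions: methacrylic anhydride, Et3N, DMAP (cat.), CH2Cl2, 0 °C
Reagents that add atoms: methacrylic anhydride, CC(=C)C(=O)OC(=O)C(C)=C
Why: Nucleophile-catalysed acylation of the secondary C8 alcohol should give the target without touching the α-methylene lactone.

Compound list
1 | tert-butyldimethyl(prop-2-yn-1-yloxy)silane | C#CCO[Si](C)(C)C(C)(C)C | starting material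
2 | acrolein | C=CC=O | starting material
3 | (3S)-6-[(tert-butyldimethylsilyl)oxy]hex-1-en-4-yn-3-ol | C=C[C@H](O)C#CCO[Si](C)(C)C(C)(C)C | intermediate
4 | (3S,4Z)-6-[(tert-butyldimethylsilyl)oxy]-5-iodohexa-1,4-dien-3-ol | C=C[C@H](O)/C=C(\I)CO[Si](C)(C)C(C)(C)C | intermediate
5 | (3S,4Z)-3,6-bis[(tert-butyldimethylsilyl)oxy]-5-iodohexa-1,4-diene | C=C[C@H](O[Si](C)(C)C(C)(C)C)/C=C(\I)CO[Si](C)(C)C(C)(C)C | intermediate
6 | tributyl(1-ethoxyvinyl)stannane | CCCC[Sn](CCCC)(CCCC)C(=C)OCC | starting material
7 | (3Z,5S)-5-[(tert-butyldimethylsilyl)oxy]-3-{[(tert-butyldimethylsilyl)oxy]methyl}-2-ethoxyhepta-1,3,6-triene | C=C(OCC)/C(CO[Si](C)(C)C(C)(C)C)=C\[C@@H](O[Si](C)(C)C(C)(C)C)C=C | intermediate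
8 | (3Z,5S)-5-[(tert-butyldimethylsilyl)oxy]-3-{[(tert-butyldimethylsilyl)oxy]methyl}hepta-3,6-dien-2-one | CC(=O)/C(CO[Si](C)(C)C(C)(C)C)=C\[C@@H](O[Si](C)(C)C(C)(C)C)C=C | intermediate
9 | 2,2-dimethoxyacetaldehyde | COC(OC)C=O | starting material
10 | triethyl 2-phosphonopropionate | CCOC(=O)C(C)P(=O)(OCC)OCC | starting material
11 | ethyl (2E)-4,4-dimethoxy-2-methylbut-2-enoate | CCOC(=O)/C(C)=C/C(OC)OC | intermediate
12 | (2E)-4,4-dimethoxy-2-methylbut-2-enoic acid | OC(=O)/C(C)=C/C(OC)OC | intermediate
13 | pentafluorophenyl (2E)-4,4-dimethoxy-2-methylbut-2-enoate | COC(OC)/C=C(\C)C(=O)Oc1c(F)c(F)c(F)c(F)c1F | intermediate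
14 | (2E,7Z,9S)-9-[(tert-butyldimethylsilyl)oxy]-7-{[(tert-butyldimethylsilyl)oxy]methyl}-1,1-dimethoxy-3-methylundeca-2,7,10-triene-4,6-dione | COC(OC)/C=C(\C)C(=O)CC(=O)/C(CO[Si](C)(C)C(C)(C)C)=C\[C@@H](O[Si](C)(C)C(C)(C)C)C=C | intermediate
15 | (2E,7Z,9S)-9-[(tert-butyldimethylsilyl)oxy]-7-{[(tert-butyldimethylsilyl)oxy]methyl}-3-methyl-4,6-dioxoundeca-2,7,10-trienal | O=C/C=C(\C)C(=O)CC(=O)/C(CO[Si](C)(C)C(C)(C)C)=C\[C@@H](O[Si](C)(C)C(C)(C)C)C=C | intermediate
16 | 2-[(2R)-5-{(2Z,4S)-1,4-bis[(tert-butyldimethylsilyl)oxy]hexa-2,5-dien-2-yl}-2-methyl-3-oxo-2,3-dihydrofuran-2-yl]acetaldehyde | O=CC[C@@]1(C)OC(=CC1=O)/C(CO[Si](C)(C)C(C)(C)C)=C\[C@@H](O[Si](C)(C)C(C)(C)C)C=C | intermediate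
17 | 2-[(2R)-5-[(2Z,4S)-1,4-dihydroxyhexa-2,5-dien-2-yl]-2-methyl-3-oxo-2,3-dihydrofuran-2-yl]acetaldehyde | O=CC[C@@]1(C)OC(=CC1=O)/C(CO)=C\[C@@H](O)C=C | intermediate
18 | (2Z,4S)-4-hydroxy-2-[(5R)-5-methyl-4-oxo-5-(2-oxoethyl)-4,5-dihydrofuran-2-yl]hexa-2,5-dien-1-yl acetate | O=CC[C@@]1(C)OC(=CC1=O)/C(COC(C)=O)=C\[C@@H](O)C=C | intermediate
19 | 2-(bromomethyl)acrylic acid | OC(=O)C(=C)CBr | starting material
20 | (3S,4Z)-6-acetoxy-5-[(5R)-5-methyl-4-oxo-5-(2-oxoethyl)-4,5-dihydrofuran-2-yl]hexa-1,4-dien-3-yl 2-(bromomethyl)acrylate | O=CC[C@@]1(C)OC(=CC1=O)/C(COC(C)=O)=C\[C@@H](OC(=O)C(=C)CBr)C=C | intermediate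
21 | (2Z)-3-[(2R)-4-(bromomethyl)-5-oxo-2,5-dihydrofuran-2-yl]-2-[(5R)-5-methyl-4-oxo-5-(2-oxoethyl)-4,5-dihydrofuran-2-yl]prop-2-en-1-yl acetate | O=CC[C@@]1(C)OC(=CC1=O)/C(COC(C)=O)=C\[C@H]2OC(=O)C(CBr)=C2 | intermediate
22 | (4Z,6R,7R,8S,10R)-15-acetoxy-8-hydroxy-1-oxo-3,10-epoxygermacra-2,4,11(13)-trien-12,6-olide | O[C@H]1C[C@@]2(C)OC(=CC2=O)/C(COC(C)=O)=C\[C@H]2OC(=O)C(=C)[C@H]12 | intermediate
23 | (4Z,6R,7R,8S,10R)-15-acetoxy-8-(methacryloyloxy)-1-oxo-3,10-epoxygermacra-2,4,11(13)-trien-12,6-olide (CNP0179932.1) | C=C(C)C(=O)O[C@H]1C[C@@]2(C)OC(=CC2=O)/C(COC(C)=O)=C\[C@H]2OC(=O)C(=C)[C@H]12 | target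

Total step count: 14. Longest linear sequence: 11 steps (steps 1–4 and 8–14).

Steps most likely to fail

Step 8 (Proposed new method). The catalyst may lose control of oxygen delivery to C10: the uncatalysed closure may compete, the enal may scramble E/Z through dienamine formation at the C14 methyl, or C10 may epimerise by retro-oxa-Michael and re-addition in the product enamine. Competing 6-endo closure onto C9 and γ-deprotonation of 8 are further risks. The fallback sets out from 8 and uses known chemistry. LiN(SiMe3)2 and then 2-bromopropanoyl chloride should give, by C-acylation and 5-exo-tet O-alkylation in the same flask (again forming C2–C1 and O–C10 together), the 2-methyl-3(2H)-furanone F1, whose C10 still bears a hydrogen. A cinchona-derived bifunctional thiourea then catalyses the Michael addition of F1 to nitroethylene and sets the C10 quaternary centre in the nitroethyl furanone F2 (catalyst pseudo-enantiomer chosen for 10R). A buffered Nef reaction with TiCl3 and NH4OAc converts the nitromethylene group into the aldehyde and comes back to the route at 16.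

Step 13. The ring may fail to close cleanly (oligomerisation), or the tether may force addition through the other aldehyde face, which would invert C8. The fallback sets out from 21: if the allylation closes the ring through the opposite face, the C8-epimeric alcohol F3 is esterified with methacrylic acid under Mitsunobu conditions (PPh3, DIAD, THF), which installs the methacrylate with inversion at C8 and comes back to the route at 23.

Step 11. Acylation of the hindered alcohol may be slow, so that the amine catalyst is alkylated by the allylic bromide and the free C6 hydroxyl adds to C3 of the vinylogous ester with opening of the furanone (isomerisation to a furan). The fallback sets out from 18. Esterification with 2-{[(tert-butyldimethylsilyl)oxy]methyl}acrylic acid (DCC, stoichiometric DMAP, which is now tolerated) should give the silyloxymethylacrylate ester F4. Ring-closing metathesis gives the silyloxymethyl butenolide F5, HF·pyridine gives the hydroxymethyl butenolide F6, and CBr4/PPh3 converts the alcohol into the bromide, coming back to the route at 21.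

Further compounds
F1 | step 8 | 5-{(2Z,4S)-1,4-bis[(tert-butyldimethylsilyl)oxy]hexa-2,5-dien-2-yl}-2-methylfuran-3(2H)-one | CC1OC(=CC1=O)/C(CO[Si](C)(C)C(C)(C)C)=C\[C@@H](O[Si](C)(C)C(C)(C)C)C=C
F2 | step 8 | (2R)-5-{(2Z,4S)-1,4-bis[(tert-butyldimethylsilyl)oxy]hexa-2,5-dien-2-yl}-2-methyl-2-(2-nitroethyl)furan-3(2H)-one | O=[N+]([O-])CC[C@@]1(C)OC(=CC1=O)/C(CO[Si](C)(C)C(C)(C)C)=C\[C@@H](O[Si](C)(C)C(C)(C)C)C=C
F3 | step 13 | (4Z,6R,7R,8R,10R)-15-acetoxy-8-hydroxy-1-oxo-3,10-epoxygermacra-2,4,11(13)-trien-12,6-olide | O[C@@H]1C[C@@]2(C)OC(=CC2=O)/C(COC(C)=O)=C\[C@H]2OC(=O)C(=C)[C@H]12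
F4 | step 11 | (3S,4Z)-6-acetoxy-5-[(5R)-5-methyl-4-oxo-5-(2-oxoethyl)-4,5-dihydrofuran-2-yl]hexa-1,4-dien-3-yl 2-{[(tert-butyldimethylsilyl)oxy]methyl}acrylate | O=CC[C@@]1(C)OC(=CC1=O)/C(COC(C)=O)=C\[C@@H](OC(=O)C(=C)CO[Si](C)(C)C(C)(C)C)C=C
F5 | step 11 | (2Z)-3-[(2R)-4-{[(tert-butyldimethylsilyl)oxy]methyl}-5-oxo-2,5-dihydrofuran-2-yl]-2-[(5R)-5-methyl-4-oxo-5-(2-oxoethyl)-4,5-dihydrofuran-2-yl]prop-2-en-1-yl acetate | O=CC[C@@]1(C)OC(=CC1=O)/C(COC(C)=O)=C\[C@H]2OC(=O)C(CO[Si](C)(C)C(C)(C)C)=C2
F6 | step 11 | (2Z)-3-[(2R)-4-(hydroxymethyl)-5-oxo-2,5-dihydrofuran-2-yl]-2-[(5R)-5-methyl-4-oxo-5-(2-oxoethyl)-4,5-dihydrofuran-2-yl]prop-2-en-1-yl acetate | O=CC[C@@]1(C)OC(=CC1=O)/C(COC(C)=O)=C\[C@H]2OC(=O)C(CO)=C2
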